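**Assumptions:** (1) The SMILES `OC(=O)/C(C)=C/C` is the E isomer, so the C8 ester is a tiglate, not an angelate. (2) (R)-Citramalic acid is treated as commercially available. (3) The target numbering is furanoheliangolide numbering: C6 bears the lactone O, C8 the tiglate, C10 is the quaternary carbon, and C15 is the CH2OH on C4. (4) The target is (6R,7R,8S,10R), with a trans-fused 6,7-lactone.

## Retrosynthesis

1. The target comes from late tiglation of the C8 alcohol and removal of a C15 silyl ether.
2. The 10-membered carbocycle is closed last by an intramolecular Cr(II) allylation (C7–C8). A preformed 3-(bromomethyl)butenolide, which already contains the 12,6-lactone and the C6 centre, adds through its ring β-carbon (C7) to the C8 aldehyde. One step sets C7 (trans to C6) and C8 (anti, E-chair transition state) and unveils the exocyclic methylene. This is the bold step.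
3. The butenolide comes from ring-closing metathesis of a 2-(bromomethyl)acrylate ester of a chiral divinyl carbinol, with C6 set by CBS reduction.
4. The 3(2H)-furanone comes from 5-endo oxa-Michael cyclisation of a tertiary α-hydroxy ynone, which is built by Sonogashira coupling of a Z-vinyl iodide with a propargylic alcohol.
5. C10 comes from (R)-citramalic acid. The Z-C4=C5 olefin and C15 come from 2-butyne-1,4-diol via Red-Al/I2.
6. Rings form in the order furanone, then butenolide, then carbocycle.

## Route

**Step 1**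
Reactants: 1 (R)-citramalic acid
Product: 2 (R)-2-methylbutane-1,2,4-triol
Conditions: BH3·SMe2, THF, 0 °C → reflux; MeOH quench
Reagents that add atoms: none
Why: Borane reduces both carboxylic acids chemoselectively. No bond to the tertiary carbinol carbon changes, so C10 keeps its configuration.

**Step 2**
Reactants: 2; 3 TBSCl
Product: 4 (R)-4-(TBSO)-2-methylbutane-1,2-diol
Conditions: TBSCl (1.0 equiv), imidazole, CH2Cl2, –20 °C
Reagents that add atoms: TBSCl `C[Si](C)(Cl)C(C)(C)C`
Why: Silylation occurs at the unhindered primary OH (the future C8–O) rather than the neopentyl primary OH or the tertiary OH.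

**Step 3**
Reactants: 4
Product: 5 (R)-4-(TBSO)-2-hydroxy-2-methylbutanal
Conditions: TEMPO (cat.), PhI(OAc)2, CH2Cl2, rt
Reagents that add atoms: none
Why: TEMPO/BAIB oxidation of the only free primary alcohol. The α-carbon is quaternary, so the aldehyde cannot epimerise.

**Step 4**
Reactants: 5; 6 ethynylmagnesium bromide
Product: 7 (4R)-6-(TBSO)-4-methylhex-1-yne-3,4-diol (C3 epimeric mixture)
Conditions: HC≡CMgBr (3 equiv), THF, –78 → 0 °C
Reagents that add atoms: ethynylmagnesium bromide `C#C[Mg]Br`
Why: Grignard 1,2-addition. The new C1 carbinol stereocentre is destroyed by oxidation in step 13, so the epimer ratio does not matter.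

**Step 5**
Reactants: 8 but-2-yne-1,4-diol; 9 TBDPSCl
Product: 10 4-(TBDPSO)but-2-yn-1-ol
Conditions: NaH (1.0 equiv), THF, 0 °C; then TBDPSCl
Reagents that add atoms: TBDPSCl `CC(C)(C)[Si](Cl)(c1ccccc1)c1ccccc1`
Why: Statistical mono-silylation of a symmetric diol.

**Step 6**
Reactants: 10; 11 iodine
Product: 12 (2Z)-4-(TBDPSO)-3-iodobut-2-en-1-ol
Conditions: Red-Al, THF, 0 °C; then I2, –78 °C
Reagents that add atoms: I2 `II`
Why: Alkoxide-directed trans-hydroalumination through a five-membered oxa-alumina-cycle places Al on C3, and iodinolysis gives the Z-vinyl iodide. The CH2OH and I end up cis, which is the geometry needed for C6 cis to C3 in the natural product.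

**Step 7**
Reactants: 12
Product: 13 (2Z)-4-(TBDPSO)-3-iodobut-2-enal
Conditions: MnO2, CH2Cl2, rt
Reagents that add atoms: none
Why: MnO2 oxidises the allylic alcohol selectively and leaves the olefin geometry intact.

**Step 8**
Reactants: 13; 14 vinylmagnesium bromide
Product: 15 (rac,4Z)-6-(TBDPSO)-5-iodohexa-1,4-dien-3-ol
Conditions: CH2=CHMgBr, THF, –78 °C
Reagents that add atoms: vinylmagnesium bromide `C=C[Mg]Br`
Why: 1,2-Addition to the enal. The racemic stereocentre is erased in step 9.

**Step 9**
Reactants: 15
Product: 16 (4Z)-6-(TBDPSO)-5-iodohexa-1,4-dien-3-one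
Conditions: Dess–Martin periodinane, NaHCO3, CH2Cl2, 0 °C
Reagents that add atoms: none
Why: Oxidation to the unsymmetrical divinyl ketone, which is used immediately.

**Step 10**
Reactants: 16
Product: 17 (3S,4Z)-6-(TBDPSO)-5-iodohexa-1,4-dien-3-ol
Conditions: (R)-Me-CBS (20 mol%), BH3·SMe2, THF, –30 °C
Reagents that add atoms: none
Why: Corey–Bakshi–Shibata reduction sets C6. The bulky (Z)-β-iodo-β-silyloxymethyl vinyl group is the large substituent and the plain vinyl group the small one. The (R)-catalyst gives the alcohol whose spatial arrangement matches target C6 (R); the descriptor is S here only because the CIP priorities differ.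

**Step 11**
Reactants: 17; 18 TESOTf
Product: 19 TES ether of 17
Conditions: TESOTf, 2,6-lutidine, CH2Cl2, –78 °C
Reagents that add atoms: TESOTf `CC[Si](CC)(CC)OS(=O)(=O)C(F)(F)F`
Why: Protects C6–OH so it survives the MnO2 oxidation in step 13. TES is chosen because it can be removed selectively later in the presence of the primary TBS and TBDPS ethers.

**Step 12**
Reactants: 19; 7
Product: 20 enyne diol
Conditions: Pd(PPh3)4 (5 mol%), CuI (10 mol%), iPr2NH, THF, rt
Reagents that add atoms: none beyond the two reactants
Why: Sonogashira coupling proceeds with retention of the Z geometry, giving C3–C4 with C6 cis to C3.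

**Step 13**
Reactants: 20
Product: 21 enynone (α-hydroxy ynone)
Conditions: MnO2, CH2Cl2, rt
Reagents that add atoms: none
Why: MnO2 oxidises the propargylic secondary alcohol. The tertiary OH and all silyl ethers are untouched, and both C1 epimers give the same ketone.

**Step 14**
Reactants: 21
Product: 22 3(2H)-furanone
Conditions: DBU (10 mol%), CH2Cl2, 0 °C
Reagents that add atoms: none
Why: The tertiary alkoxide undergoes 5-endo-dig oxa-Michael addition to C3 of the ynone, and protonation gives the furan-3(2H)-one. The quaternary C10 stereocentre is not involved and cannot epimerise.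

**Step 15**
Reactants: 22
Product: 23 free C6 alcohol
Conditions: PPTS, MeOH/CH2Cl2, 0 °C
Reagents that add atoms: none
Why: Secondary TES ethers cleave much faster than the primary TBS and TBDPS ethers under these conditions.

**Step 16**
Reactants: 23; 24 2-(bromomethyl)acrylic acid
Product: 25 C6 acrylate ester
Conditions: EDC·HCl, DMAP (cat.), CH2Cl2, 0 °C
Reagents that add atoms: 2-(bromomethyl)acrylic acid `C=C(CBr)C(=O)O`
Why: Steglich esterification, with no change at C6.

**Step 17**
Reactants: 25
Product: 26 (5R)-3-(bromomethyl)butenolide bearing the furanone side chain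
Conditions: Hoveyda–Grubbs II (10 mol%), CH2Cl2 (5 mM), 40 °C
Reagents that add atoms: none (ethylene is lost)
Why: Ring-closing metathesis between the acrylate and the C7 vinyl group forms the 12,6-butenolide. The trisubstituted dienyl olefin is too hindered to react, and C6 is untouched.

**Step 18**
Reactants: 26
Product: 27 primary alcohol
Conditions: 48% aq. HF, MeCN, 0 °C
Reagents that add atoms: none
Why: The primary TBS ether is removed while the TBDPS ether, the allylic bromide and the butenolide survive. Non-nucleophilic acidic conditions avoid pyridine or fluoride attacking the bromide.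

**Step 19**
Reactants: 27
Product: 28 aldehyde (NHK precursor)
Conditions: Dess–Martin periodinane, NaHCO3, CH2Cl2, 0 °C
Reagents that add atoms: none
Why: Buffered oxidation of the primary alcohol. The aldehyde is used immediately, because it is β-alkoxy and could eliminate.

**Step 20**
Reactants: 28
Product: 29 macrocyclic C8 alcohol (15-O-TBDPS-8-O-deacyl lychnophorolide B)
Conditions: CrCl2 (10 equiv), THF/DMF (9:1), 0.002 M (slow addition of 28), 25 °C
Reagents that add atoms: none (Br is lost; the alkoxide becomes OH on workup)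
Why: Intramolecular Nozaki–Hiyama–Kishi (Barbier-type) allylation. The allylchromium reacts at C7, the ring β-carbon. Because C6 is trans to the CH2Cr arm, this is an E-type allyl unit. A chair transition state therefore gives the anti C7/C8 relationship, which is (7R,8S) given C6 (R), and attack on the face opposite the C6 substituent gives the trans-fused lactone. The same step creates the exocyclic methylene and the 10-membered ring.
Proposed new method: This extends the known intermolecular Zn/In/Cr allylation of aldehydes with 3-(bromomethyl)-2(5H)-furanone to a macrocyclisation. The closest known reaction type is intramolecular NHK ring closure in germacranolide syntheses.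

**Step 21**
Reactants: 29; 30 tiglic acid
Product: 31 C8 tiglate, C15-OTBDPS
Conditions: tiglic acid, 2,4,6-Cl3C6H2COCl, Et3N, THF, 0 °C; then 29, DMAP, toluene, rt
Reagents that add atoms: tiglic acid `OC(=O)/C(C)=C/C`
Why: Yamaguchi esterification. The C8 configuration is retained and the E olefin is preserved. C15 is still protected, so only one free OH is present.

**Step 22**
Reactants: 31
Product: 32 Lychnophorolide B
Conditions: HF·pyridine, THF, 0 °C → rt
Reagents that add atoms: none
Why: Fluoride-mediated cleavage of the primary TBDPS ether gives the C15 allylic alcohol. The lactone, furanone and tiglate are unaffected.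

## Compound list

| No. | Name | SMILES | Role |
|---|---|---|---|
| 1 | (R)-citramalic acid | `OC(=O)[C@@](C)(CC(=O)O)O` | starting material |
| 2 | (R)-2-methylbutane-1,2,4-triol | `OC[C@@](C)(CCO)O` | intermediate |
| 3 | TBSCl | `C[Si](C)(Cl)C(C)(C)C` | starting material (reagent) |
| 4 | (R)-4-(TBSO)-2-methylbutane-1,2-diol | `OC[C@@](C)(CCO[Si](C)(C)C(C)(C)C)O` | intermediate |
| 5 | (R)-4-(TBSO)-2-hydroxy-2-methylbutanal | `O=C[C@@](C)(CCO[Si](C)(C)C(C)(C)C)O` | intermediate |
| 6 | ethynylmagnesium bromide | `C#C[Mg]Br` | starting material (reagent) |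
| 7 | (4R)-6-(TBSO)-4-methylhex-1-yne-3,4-diol (C3 epimers) | `C#CC(O)[C@@](C)(CCO[Si](C)(C)C(C)(C)C)O` | intermediate |
| 8 | but-2-yne-1,4-diol | `OCC#CCO` | starting material |
| 9 | TBDPSCl | `CC(C)(C)[Si](Cl)(c1ccccc1)c1ccccc1` | starting material (reagent) |
| 10 | 4-(TBDPSO)but-2-yn-1-ol | `OCC#CCO[Si](c1ccccc1)(c1ccccc1)C(C)(C)C` | intermediate |
| 11 | iodine | `II` | starting material (reagent) |
| 12 | (2Z)-4-(TBDPSO)-3-iodobut-2-en-1-ol | `OC/C=C(\I)CO[Si](c1ccccc1)(c1ccccc1)C(C)(C)C` | intermediate |
| 13 | (2Z)-4-(TBDPSO)-3-iodobut-2-enal | `O=C/C=C(\I)CO[Si](c1ccccc1)(c1ccccc1)C(C)(C)C` | intermediate |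
| 14 | vinylmagnesium bromide | `C=C[Mg]Br` | starting material (reagent) |
| 15 | (4Z)-6-(TBDPSO)-5-iodohexa-1,4-dien-3-ol (racemic) | `C=CC(O)/C=C(\I)CO[Si](c1ccccc1)(c1ccccc1)C(C)(C)C` | intermediate |
| 16 | (4Z)-6-(TBDPSO)-5-iodohexa-1,4-dien-3-one | `C=CC(=O)/C=C(\I)CO[Si](c1ccccc1)(c1ccccc1)C(C)(C)C` | intermediate |
| 17 | (3S,4Z)-6-(TBDPSO)-5-iodohexa-1,4-dien-3-ol | `C=C[C@H](O)/C=C(\I)CO[Si](c1ccccc1)(c1ccccc1)C(C)(C)C` | intermediate |
| 18 | TESOTf | `CC[Si](CC)(CC)OS(=O)(=O)C(F)(F)F` | starting material (reagent) |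
| 19 | C6-OTES ether of 17 | `C=C[C@H](O[Si](CC)(CC)CC)/C=C(\I)CO[Si](c1ccccc1)(c1ccccc1)C(C)(C)C` | intermediate |
| 20 | enyne diol | `C=C[C@H](O[Si](CC)(CC)CC)/C=C(\C#CC(O)[C@@](C)(CCO[Si](C)(C)C(C)(C)C)O)CO[Si](c1ccccc1)(c1ccccc1)C(C)(C)C` | intermediate |
| 21 | enynone (α-hydroxy ynone) | `C=C[C@H](O[Si](CC)(CC)CC)/C=C(\C#CC(=O)[C@@](C)(CCO[Si](C)(C)C(C)(C)C)O)CO[Si](c1ccccc1)(c1ccccc1)C(C)(C)C` | intermediate |
| 22 | 3(2H)-furanone | `C=C[C@H](O[Si](CC)(CC)CC)/C=C(/CO[Si](c1ccccc1)(c1ccccc1)C(C)(C)C)C1=CC(=O)[C@@](C)(CCO[Si](C)(C)C(C)(C)C)O1` | intermediate |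
| 23 | C6-OH furanone | `C=C[C@H](O)/C=C(/CO[Si](c1ccccc1)(c1ccccc1)C(C)(C)C)C1=CC(=O)[C@@](C)(CCO[Si](C)(C)C(C)(C)C)O1` | intermediate |
| 24 | 2-(bromomethyl)acrylic acid | `C=C(CBr)C(=O)O` | starting material (reagent) |
| 25 | C6 2-(bromomethyl)acrylate ester | `C=C[C@H](OC(=O)C(=C)CBr)/C=C(/CO[Si](c1ccccc1)(c1ccccc1)C(C)(C)C)C1=CC(=O)[C@@](C)(CCO[Si](C)(C)C(C)(C)C)O1` | intermediate |
| 26 | 3-(bromomethyl)butenolide, C8-OTBS | `BrCC1=C[C@@H](/C=C(/CO[Si](c2ccccc2)(c2ccccc2)C(C)(C)C)C2=CC(=O)[C@@](C)(CCO[Si](C)(C)C(C)(C)C)O2)OC1=O` | intermediate |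
| 27 | butenolide bromide, primary alcohol | `BrCC1=C[C@@H](/C=C(/CO[Si](c2ccccc2)(c2ccccc2)C(C)(C)C)C2=CC(=O)[C@@](C)(CCO)O2)OC1=O` | intermediate |
| 28 | butenolide bromide, C8 aldehyde | `BrCC1=C[C@@H](/C=C(/CO[Si](c2ccccc2)(c2ccccc2)C(C)(C)C)C2=CC(=O)[C@@](C)(CC=O)O2)OC1=O` | intermediate |
| 29 | macrocyclic C8 alcohol, 15-OTBDPS | `C=C1C(=O)O[C@@H]2/C=C(/CO[Si](c3ccccc3)(c3ccccc3)C(C)(C)C)C3=CC(=O)[C@@](C)(C[C@H](O)[C@@H]12)O3` | intermediate |
| 30 | tiglic acid | `OC(=O)/C(C)=C/C` | starting material (reagent) |
| 31 | C8 tiglate, 15-OTBDPS | `C=C1C(=O)O[C@@H]2/C=C(/CO[Si](c3ccccc3)(c3ccccc3)C(C)(C)C)C3=CC(=O)[C@@](C)(C[C@H](OC(=O)/C(C)=C/C)[C@@H]12)O3` | intermediate |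
| 32 | Lychnophorolide B | `C=C1C(=O)O[C@@H]2/C=C(/CO)C3=CC(=O)[C@@](C)(C[C@H](OC(=O)/C(C)=C/C)[C@@H]12)O3` | target |

**Total steps:** 22.

**Longest linear sequence:** 18 steps, from but-2-yne-1,4-diol (8) to 32. The citramalic acid branch is 4 steps and joins at step 12.

## Three steps most likely to fail

1. **Step 20 (Cr macrocyclisation).** The risks are a cis-fused or C8-epimeric product, oligomerisation, and translactonisation of the C8 alkoxide onto C12. Fallback: an intramolecular Tamaru Pd(0)/Et3B umpolung allylation of the corresponding 3-(hydroxymethyl)butenolide, which goes through a π-allylpalladium/allylborane pathway instead of allylchromium.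
2. **Step 17 (RCM of the 2-(bromomethyl)acrylate).** The allylic bromide can poison the Ru catalyst, and the γ-alkenyl butenolide is prone to racemisation. Fallback: make the ester with plain acrylic acid, close the 3-unsubstituted butenolide by RCM, then install C13 by α-iodination, Stille coupling with Bu3SnCH2OH and Appel bromination.
3. **Step 10 (CBS reduction of divinyl ketone 16).** The ketone is unstable and enantioselectivity may be modest. Fallback: skip the oxidation and resolve racemic alcohol 15 by lipase-catalysed acetylation or Sharpless kinetic resolution, recycling the unwanted enantiomer through steps 9 and 10.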